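**Retrosynthetic overview**

- Target ⇐ desilylation and C16 acetylation of a tris-silylated 6,8-dioxabicyclo[3.2.2]nonan-7-one.
- Bicycle ⇐ one carbenoid operation on a monocyclic α-diazo ester: the ring oxygen of a 2-silyloxytetrahydropyran adds to the C11 carbenoid (closes the 1,4-dioxan-2-one first), then acetal carbon C10 shifts from O to C11 (opens the pyran, closes the oxepane and the seven-membered lactone).
- Diazo ester ⇐ tertiary C7 ester of a pyranol with a (Z)-hept-5-enoic acid, then diazo transfer; pyranol ⇐ MeLi addition to an Achmatowicz pyranone ⇐ (S)-furyl carbinol.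
- Furyl carbinol ⇐ 2-furyllithium + C1–C6 aldehyde from nerol; acid ⇐ Z-selective Wittig of (4-carboxybutyl)triphenylphosphonium bromide with a silyloxyacetone.
- Ring order: furan → sacrificial pyran (Achmatowicz) → dioxanone, then oxepane and caprolactone in the same carbenoid step.

Assumption: the SMILES is taken as drawn; atoms are labelled C1–C16 along the open chain (C1 = CH2OH, C6 = ether CH, C7 = methyl-bearing lactone-O carbon, C10 = CHOH, C11 = quaternary lactone α-carbon, C16 = CH2OAc), i.e. 6S,7R,10S,11R with both trisubstituted alkenes Z.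

**Route**

Step 1
Reactants: 1 (4-carboxybutyl)triphenylphosphonium bromide; 2 1-[(tert-butyldimethylsilyl)oxy]propan-2-one
Product: 4 (Z)-7-[(tert-butyldimethylsilyl)oxy]-6-methylhept-5-enoic acid, via carboxylate ylide 3 (not isolated)
Conditions: KN(SiMe3)2 (2.1 equiv), THF, 0 °C; then 2, −78 °C to rt; dilute HCl to pH 4
Reagents that add atoms: none
Why: Salt-free Wittig olefination of an α-silyloxy ketone with a non-stabilised ylide, which places the CH2O carbon cis to the chain (Z-selective trisubstituted allylic ether synthesis) and so sets the C14=C15 geometry.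

Step 2
Reactants: 5 nerol
Product: 6 neryl tert-butyldiphenylsilyl ether
Conditions: TBDPSCl, imidazole, CH2Cl2, rt
Reagents that add atoms: tert-butyl(chloro)diphenylsilane, CC(C)(C)[Si](Cl)(c1ccccc1)c1ccccc1
Why: Standard silylation of a primary allylic alcohol; the Z C2=C3 alkene of the target comes unchanged from nerol.

Step 3
Reactants: 6 neryl tert-butyldiphenylsilyl ether
Product: 7 (Z)-6-[(tert-butyldiphenylsilyl)oxy]-4-methylhex-4-enal
Conditions: O3 (about 1 equiv, Sudan Red 7B end-point), CH2Cl2, −78 °C; then Me2S, −78 °C to rt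
Reagents that add atoms: ozone, [O-][O+]=O
Why: Chemoselective ozonolysis, since the distal isopropylidene alkene is more electron-rich and less hindered than the alkene flanked by the bulky allylic silyloxy group.

Step 4
Reactants: 7 (Z)-6-[(tert-butyldiphenylsilyl)oxy]-4-methylhex-4-enal; 8 furan
Product: 10 racemic (Z)-6-[(tert-butyldiphenylsilyl)oxy]-1-(furan-2-yl)-4-methylhex-4-en-1-ol, via 2-furyllithium 9 (not isolated)
Conditions: n-BuLi, THF, 0 °C; then 7, −78 °C; H2O
Reagents that add atoms: none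
Why: α-Lithiation of furan followed by 1,2-addition of the organolithium to the aldehyde gives the furyl carbinol needed for ring expansion.

Step 5
Reactants: 10 racemic furyl carbinol
Product: 11 (2S)-2-[(Z)-5-[(tert-butyldiphenylsilyl)oxy]-3-methylpent-3-en-1-yl]-6-hydroxy-2H-pyran-3(6H)-one (anomer mixture)
Conditions: Ti(OiPr)4 (1.0 equiv), L-(+)-diisopropyl tartrate (1.2 equiv), t-BuOOH (0.5 equiv), CH2Cl2, −20 °C; stopped below 50 % conversion, (R)-10 recovered
Reagents that add atoms: tert-butyl hydroperoxide, CC(C)(C)OO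
Why: Sharpless kinetic resolution in which the fast-reacting (S)-furyl carbinol (L-tartrate) is oxidised by the Ti–tartrate–hydroperoxide system straight to the pyranone (Achmatowicz rearrangement), fixing C6 as S.

Step 6
Reactants: 11 pyranone lactol
Product: 12 (2S,6S)-6-[(tert-butyldimethylsilyl)oxy]-2-[(Z)-5-[(tert-butyldiphenylsilyl)oxy]-3-methylpent-3-en-1-yl]-2H-pyran-3(6H)-one (2,6-trans)
Conditions: TBSCl, imidazole, CH2Cl2, 0 °C; minor cis anomer removed by chromatography
Reagents that add atoms: tert-butyl(chloro)dimethylsilane, CC(C)(C)[Si](C)(C)Cl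
Why: Anomeric O-silylation of the equilibrating lactol gives mainly the trans anomer (axial OSi, anomeric effect, side chain equatorial), which is the C10 configuration later transferred to the target.

Step 7
Reactants: 12 trans silyloxy pyranone; 4 (Z)-7-[(tert-butyldimethylsilyl)oxy]-6-methylhept-5-enoic acid
Product: 15 (2S,3R,6S)-6-[(tert-butyldimethylsilyl)oxy]-2-[(Z)-5-[(tert-butyldiphenylsilyl)oxy]-3-methylpent-3-en-1-yl]-3-methyl-3,6-dihydro-2H-pyran-3-yl (Z)-7-[(tert-butyldimethylsilyl)oxy]-6-methylhept-5-enoate, via acid chloride 13 (not isolated), via lithium alkoxide 14 (not isolated)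
Conditions: 4, 1-chloro-N,N,2-trimethylprop-1-en-1-amine, CH2Cl2, 0 °C; separately 12, MeLi (1.05 equiv), THF, −78 °C; then the acid chloride solution, −78 to 0 °C
Reagents that add atoms: methyllithium, [Li]C
Why: 1,2-Addition of MeLi by axial attack on the face opposite the pseudoaxial anomeric OTBS (same sense as hydride reductions of such pyranones) sets C7 with oxygen trans to the C6 chain, and the tertiary lithium alkoxide is O-acylated in the same flask by the acid chloride.

Step 8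
Reactants: 15 allylic tertiary ester
Product: 16 (2S,3R,6S)-6-[(tert-butyldimethylsilyl)oxy]-2-[(Z)-5-[(tert-butyldiphenylsilyl)oxy]-3-methylpent-3-en-1-yl]-3-methyltetrahydro-2H-pyran-3-yl (Z)-7-[(tert-butyldimethylsilyl)oxy]-6-methylhept-5-enoate
Conditions: 2-nitrobenzenesulfonylhydrazide, Et3N, CH2Cl2, rt
Reagents that add atoms: none
Why: Diimide reduction is selective for the cis-disubstituted ring alkene over the two trisubstituted alkenes and, unlike catalytic hydrogenation, cannot hydrogenolyse the allylic ester.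

Step 9
Reactants: 16 saturated tertiary ester
Product: 18 the 2-diazo ester of 16, (2S,3R,6S)-pyran-3-yl (Z)-7-[(tert-butyldimethylsilyl)oxy]-2-diazo-6-methylhept-5-enoate, via trifluoroacetyl ester 17 (not isolated)
Conditions: LiN(SiMe3)2, THF, −78 °C; CF3CO2CH2CF3; then MsN3, Et3N, H2O (1 equiv), MeCN, rt
Reagents that add atoms: methanesulfonyl azide, CS(=O)(=O)N=[N+]=[N-]
Why: Detrifluoroacetylative (Regitz-type) diazo transfer: Claisen activation of the ester α-CH2 as the trifluoroacetyl derivative lets the sulfonyl azide transfer N2 with loss of the activating group, and only silyl ethers (no enolisable acetate) are present.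

Step 10
Reactants: 18 α-diazo ester
Product: 20 (1R,2S,5R,9S)-2-[(tert-butyldimethylsilyl)oxy]-1-[(Z)-5-[(tert-butyldimethylsilyl)oxy]-4-methylpent-3-en-1-yl]-9-[(Z)-5-[(tert-butyldiphenylsilyl)oxy]-3-methylpent-3-en-1-yl]-5-methyl-6,8-dioxabicyclo[3.2.2]nonan-7-one, via oxonium ylide 19 (not isolated)
Conditions: Rh2(O2CCPh3)4 (2 mol %), CH2Cl2, slow addition of 18 (final 2 mM), −40 to 0 °C
Reagents that add atoms: none
Why: Proposed new method: N2 loss gives a Rh carbenoid at C11 that is attacked by the axial lone pair of the pyran oxygen (chair with the C7 ester oxygen axial), closing the 1,4-dioxan-2-one as a bicyclic oxonium ylide; the acetal carbon C10, the best migrating group because OTBS stabilises its radical or oxocarbenium character, then undergoes a [1,2]-Stevens shift from O to C11, which opens the pyran and closes the oxepane and the seven-membered lactone; C11 (R) is the only configuration the tether from C7 allows, and C10 keeps the configuration of the trans acetal by least-motion collapse of the caged pair (retention, 10S); the closest known reaction type is Rh- or Cu-catalysed oxonium ylide formation and [1,2]-Stevens rearrangement of cyclic acetals tethered to diazo esters or diazo ketones (bridged dioxabicyclic lactones from 1,3-dioxan-5-yl diazoacetates), extended here to an α-alkyl diazo ester, for which bulky triphenylacetate ligands and low temperature are chosen to outrun 1,2-hydride shift and C–H insertion.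

Step 11
Reactants: 20 tris-silylated bicyclic lactone
Product: 21 (1R,2S,5R,9S)-2-[(tert-butyldimethylsilyl)oxy]-9-[(Z)-5-[(tert-butyldiphenylsilyl)oxy]-3-methylpent-3-en-1-yl]-1-[(Z)-5-hydroxy-4-methylpent-3-en-1-yl]-5-methyl-6,8-dioxabicyclo[3.2.2]nonan-7-one
Conditions: pyridinium p-toluenesulfonate (0.2 equiv), MeOH/CH2Cl2 1:1, 0 °C to rt
Reagents that add atoms: none
Why: Acid-catalysed methanolysis removes the primary allylic TBS ether far faster than the hindered secondary TBS ether at C10 or the primary TBDPS ether at C1.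

Step 12
Reactants: 21 C16 alcohol
Product: 22 (Z)-5-[(1R,2S,5R,9S)-2-[(tert-butyldimethylsilyl)oxy]-9-[(Z)-5-[(tert-butyldiphenylsilyl)oxy]-3-methylpent-3-en-1-yl]-5-methyl-7-oxo-6,8-dioxabicyclo[3.2.2]nonan-1-yl]-2-methylpent-2-en-1-yl acetate
Conditions: Ac2O, pyridine, DMAP (cat.), CH2Cl2, 0 °C
Reagents that add atoms: acetic anhydride, CC(=O)OC(C)=O
Why: Acetylation of the only free hydroxyl places the acetate unambiguously at C16.

Step 13
Reactants: 22 bis-silylated acetate
Product: 23 target, (Z)-5-[(1R,2S,5R,9S)-2-hydroxy-9-[(Z)-5-hydroxy-3-methylpent-3-en-1-yl]-5-methyl-7-oxo-6,8-dioxabicyclo[3.2.2]nonan-1-yl]-2-methylpent-2-en-1-yl acetate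
Conditions: HF·pyridine (excess), THF/pyridine, 0 °C to rt
Reagents that add atoms: none
Why: Fluoride-mediated global desilylation under mildly acidic conditions cleaves both remaining Si–O bonds while leaving the acetate, the lactone and all four stereocentres untouched.

**Compound list**

1 | (4-carboxybutyl)triphenylphosphonium bromide | [Br-].OC(=O)CCCC[P+](c1ccccc1)(c1ccccc1)c1ccccc1 | starting material
2 | 1-[(tert-butyldimethylsilyl)oxy]propan-2-one | CC(=O)CO[Si](C)(C)C(C)(C)C | starting material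
3 | potassium 5-(triphenylphosphoranylidene)pentanoate (carboxylate ylide) | [K+].[O-]C(=O)CCCC=P(c1ccccc1)(c1ccccc1)c1ccccc1 | intermediate
4 | (Z)-7-[(tert-butyldimethylsilyl)oxy]-6-methylhept-5-enoic acid | OC(=O)CCC/C=C(C)\CO[Si](C)(C)C(C)(C)C | intermediate
5 | nerol, (Z)-3,7-dimethylocta-2,6-dien-1-ol | CC(C)=CCC/C(C)=C\CO | starting material
6 | neryl tert-butyldiphenylsilyl ether | CC(C)=CCC/C(C)=C\CO[Si](c1ccccc1)(c1ccccc1)C(C)(C)C | intermediate
7 | (Z)-6-[(tert-butyldiphenylsilyl)oxy]-4-methylhex-4-enal | O=CCC/C(C)=C\CO[Si](c1ccccc1)(c1ccccc1)C(C)(C)C | intermediate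
8 | furan | c1ccoc1 | starting material
9 | 2-furyllithium | [Li]c1ccco1 | intermediate
10 | racemic (Z)-6-[(tert-butyldiphenylsilyl)oxy]-1-(furan-2-yl)-4-methylhex-4-en-1-ol | OC(CC/C(C)=C\CO[Si](c1ccccc1)(c1ccccc1)C(C)(C)C)c1ccco1 | intermediate
11 | (2S)-2-[(Z)-5-[(tert-butyldiphenylsilyl)oxy]-3-methylpent-3-en-1-yl]-6-hydroxy-2H-pyran-3(6H)-one, anomer mixture | O=C1C=CC(O)O[C@H]1CC/C(C)=C\CO[Si](c2ccccc2)(c2ccccc2)C(C)(C)C | intermediate
12 | (2S,6S)-6-[(tert-butyldimethylsilyl)oxy]-2-[(Z)-5-[(tert-butyldiphenylsilyl)oxy]-3-methylpent-3-en-1-yl]-2H-pyran-3(6H)-one | O=C1C=C[C@H](O[Si](C)(C)C(C)(C)C)O[C@H]1CC/C(C)=C\CO[Si](c2ccccc2)(c2ccccc2)C(C)(C)C | intermediate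
13 | (Z)-7-[(tert-butyldimethylsilyl)oxy]-6-methylhept-5-enoyl chloride | ClC(=O)CCC/C=C(C)\CO[Si](C)(C)C(C)(C)C | intermediate
14 | lithium (2S,3R,6S)-6-[(tert-butyldimethylsilyl)oxy]-2-[(Z)-5-[(tert-butyldiphenylsilyl)oxy]-3-methylpent-3-en-1-yl]-3-methyl-3,6-dihydro-2H-pyran-3-olate | [Li]O[C@]1(C)C=C[C@H](O[Si](C)(C)C(C)(C)C)O[C@H]1CC/C(C)=C\CO[Si](c2ccccc2)(c2ccccc2)C(C)(C)C | intermediate
15 | (2S,3R,6S)-3,6-dihydro-2H-pyran-3-yl (Z)-7-silyloxy-6-methylhept-5-enoate (allylic tertiary ester, substituents as in step 7) | CC(C)(C)[Si](C)(C)OC/C(C)=C\CCCC(=O)O[C@]1(C)C=C[C@H](O[Si](C)(C)C(C)(C)C)O[C@H]1CC/C(C)=C\CO[Si](c2ccccc2)(c2ccccc2)C(C)(C)C | intermediate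
16 | (2S,3R,6S)-tetrahydro-2H-pyran-3-yl (Z)-7-silyloxy-6-methylhept-5-enoate (saturated tertiary ester, substituents as in step 8) | CC(C)(C)[Si](C)(C)OC/C(C)=C\CCCC(=O)O[C@]1(C)CC[C@H](O[Si](C)(C)C(C)(C)C)O[C@H]1CC/C(C)=C\CO[Si](c2ccccc2)(c2ccccc2)C(C)(C)C | intermediate
17 | 2-(trifluoroacetyl) derivative of ester 16 (C11 epimers) | CC(C)(C)[Si](C)(C)OC/C(C)=C\CCC(C(=O)C(F)(F)F)C(=O)O[C@]1(C)CC[C@H](O[Si](C)(C)C(C)(C)C)O[C@H]1CC/C(C)=C\CO[Si](c2ccccc2)(c2ccccc2)C(C)(C)C | intermediate
18 | 2-diazo derivative of ester 16 | CC(C)(C)[Si](C)(C)OC/C(C)=C\CCC(=[N+]=[N-])C(=O)O[C@]1(C)CC[C@H](O[Si](C)(C)C(C)(C)C)O[C@H]1CC/C(C)=C\CO[Si](c2ccccc2)(c2ccccc2)C(C)(C)C | intermediate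
19 | bicyclic oxonium ylide (ring oxygen bonded to C6, C10 and carbanionic C11) | CC(C)(C)[Si](C)(C)OC/C(C)=C\CC[C-]1C(=O)O[C@]2(C)CC[C@H](O[Si](C)(C)C(C)(C)C)[O+]1[C@H]2CC/C(C)=C\CO[Si](c3ccccc3)(c3ccccc3)C(C)(C)C | intermediate
20 | (1R,2S,5R,9S)-tris-silylated 6,8-dioxabicyclo[3.2.2]nonan-7-one (C10-OTBS, C16-OTBS, C1-OTBDPS) | CC(C)(C)[Si](C)(C)OC/C(C)=C\CC[C@@]12O[C@@H](CC/C(C)=C\CO[Si](c3ccccc3)(c3ccccc3)C(C)(C)C)[C@@](C)(CC[C@@H]1O[Si](C)(C)C(C)(C)C)OC2=O | intermediate
21 | C16 alcohol (C10-OTBS, C1-OTBDPS) | OC/C(C)=C\CC[C@@]12O[C@@H](CC/C(C)=C\CO[Si](c3ccccc3)(c3ccccc3)C(C)(C)C)[C@@](C)(CC[C@@H]1O[Si](C)(C)C(C)(C)C)OC2=O | intermediate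
22 | C16 acetate (C10-OTBS, C1-OTBDPS) | CC(=O)OC/C(C)=C\CC[C@@]12O[C@@H](CC/C(C)=C\CO[Si](c3ccccc3)(c3ccccc3)C(C)(C)C)[C@@](C)(CC[C@@H]1O[Si](C)(C)C(C)(C)C)OC2=O | intermediate
23 | CNP0174851.1 | CC(=O)OC/C(C)=C\CC[C@@]12O[C@@H](CC/C(C)=C\CO)[C@@](C)(CC[C@@H]1O)OC2=O | target

**Step count and risks**

Total step count: 13. Longest linear sequence: 12 (steps 2–13, from nerol); the acid arm (step 1) joins at step 7.

Most likely to fail:

Step 10 (carbenoid cascade; risks are 1,2-hydride shift to the enoate, C–H insertion at C6–H or C16–H, or the C10 epimer). The fallback sets out from 18 and returns at 20. Buffered Bu4NF/AcOH at −20 °C removes only the anomeric silyl group to give the lactol diazo ester F1. Rh2(OAc)4 in CH2Cl2 then acts on the lactol/hydroxy-aldehyde equilibrium: O–H insertion of the C6 hydroxyl (or ylide formation at the hemiacetal ring oxygen) gives the dioxanone enol, which is trapped by the tethered C10 aldehyde in an intramolecular aldol to the C10-hydroxy bicyclic lactone F2. TBSOTf/2,6-lutidine converts F2 into 20.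

Step 9 (enolisation and diazo transfer on a hindered tertiary ester). The fallback sets out from 12 and returns at 18, avoiding any ester enolate. Lithium alkoxide 14 (from 12 and MeLi) is quenched with diketene to the allylic acetoacetate F3, and diimide reduction gives the saturated acetoacetate F4. Separately, (3-hydroxypropyl)triphenylphosphonium bromide is deprotonated twice with KN(SiMe3)2 to the oxido ylide F5, which reacts with 2 to give (Z)-5-[(tert-butyldimethylsilyl)oxy]-4-methylpent-3-en-1-ol F6; I2/PPh3/imidazole converts this into the homoallylic iodide F7. Alkylation of F4 with F7 (K2CO3, DMF) gives the α-alkyl acetoacetate F8, and deacetylative diazo transfer (MsN3, DBU, MeCN) delivers 18.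

Step 5 (kinetic resolution with in-situ ring expansion; at most 50 % yield and product ee depends on the rate ratio). The fallback sets out from 10 and returns at 11. MnO2 oxidises 10 to the furyl ketone F9. Asymmetric transfer hydrogenation with RuCl[(S,S)-TsDPEN](p-cymene) and HCO2H/Et3N gives the (S)-furyl carbinol F10 with full material throughput. NBS in buffered THF/H2O (NaHCO3, 0 °C) performs the Achmatowicz rearrangement to 11.

**Further compounds**

F1 | step 10 | (2S,3R)-6-hydroxy-tetrahydro-2H-pyran-3-yl 2-diazo ester (lactol diazo ester, anomer mixture) | CC(C)(C)[Si](C)(C)OC/C(C)=C\CCC(=[N+]=[N-])C(=O)O[C@]1(C)CCC(O)O[C@H]1CC/C(C)=C\CO[Si](c2ccccc2)(c2ccccc2)C(C)(C)C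
F2 | step 10 | C10-hydroxy bicyclic lactone (C16-OTBS, C1-OTBDPS) | CC(C)(C)[Si](C)(C)OC/C(C)=C\CC[C@@]12O[C@@H](CC/C(C)=C\CO[Si](c3ccccc3)(c3ccccc3)C(C)(C)C)[C@@](C)(CC[C@@H]1O)OC2=O
F3 | step 9 | allylic acetoacetate of the dihydropyranol | CC(=O)CC(=O)O[C@]1(C)C=C[C@H](O[Si](C)(C)C(C)(C)C)O[C@H]1CC/C(C)=C\CO[Si](c2ccccc2)(c2ccccc2)C(C)(C)C
F4 | step 9 | saturated acetoacetate of the tetrahydropyranol | CC(=O)CC(=O)O[C@]1(C)CC[C@H](O[Si](C)(C)C(C)(C)C)O[C@H]1CC/C(C)=C\CO[Si](c2ccccc2)(c2ccccc2)C(C)(C)C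
F5 | step 9 | potassium 3-(triphenylphosphoranylidene)propan-1-olate (oxido ylide) | [K+].[O-]CCC=P(c1ccccc1)(c1ccccc1)c1ccccc1
F6 | step 9 | (Z)-5-[(tert-butyldimethylsilyl)oxy]-4-methylpent-3-en-1-ol | OCC/C=C(C)\CO[Si](C)(C)C(C)(C)C
F7 | step 9 | (Z)-tert-butyl[(5-iodo-2-methylpent-2-en-1-yl)oxy]dimethylsilane | ICC/C=C(C)\CO[Si](C)(C)C(C)(C)C
F8 | step 9 | α-alkyl acetoacetate (C11 epimers) | CC(=O)C(CC/C=C(C)\CO[Si](C)(C)C(C)(C)C)C(=O)O[C@]1(C)CC[C@H](O[Si](C)(C)C(C)(C)C)O[C@H]1CC/C(C)=C\CO[Si](c2ccccc2)(c2ccccc2)C(C)(C)C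
F9 | step 5 | (Z)-6-[(tert-butyldiphenylsilyl)oxy]-1-(furan-2-yl)-4-methylhex-4-en-1-one | O=C(CC/C(C)=C\CO[Si](c1ccccc1)(c1ccccc1)C(C)(C)C)c1ccco1
F10 | step 5 | (S,Z)-6-[(tert-butyldiphenylsilyl)oxy]-1-(furan-2-yl)-4-methylhex-4-en-1-ol | O[C@@H](CC/C(C)=C\CO[Si](c1ccccc1)(c1ccccc1)C(C)(C)C)c1ccco1
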